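## The problem

Flavan numbering is used throughout (O1, C2, C3, C4, C4a, C5–C8, C8a; ring B C1'–C6').

- The target is a flavan. Ring A (oxygens on C5 and C7) is fused to the pyran ring C (O1, C2, C3, C4), ring B (oxygens on C3' and C4') sits on C2, and galloyl esters sit on O7 and O4'. O5–H, O3'–H and the secondary O3–H stay free.
- The first task is regiochemical. Two of four similar phenols must be acylated, one on each ring. In the finished flavan C4 is a methylene group and ring B is insulated from ring A, so nothing tells O7 from O5 or O4' from O3'.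
- The structure offers a way out. O7 is para to C4a and O4' is para to C1', the two ring carbons that carry the C4–C3–C2 bridge. In building blocks where C4 and C2 are still carbonyl carbons, O7–H and O4'–H are therefore the most acidic, non-chelated hydroxyls. The two oxygens ortho to the C4 carbonyl (future O5 and O1) are told apart by the hydrogen bond that only one of them can keep.
- The second task is stereochemical. C2 (R) and C3 (S) are the only stereocentres, adjacent and trans. Either could direct the other, but the absolute configuration must come from a reagent or catalyst.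
- The feature that makes the key step possible: C2 carries H, C3 carries OH and C4 carries no substituent. The trans pair is thus the product of a syn addition of H and OH across C2=C3 of an achiral 2-aryl-4H-chromene, in which O1 and ring B on C2 both send boron to C3.
- Sensitive points: the aryl gallates are cleaved by bases and nucleophiles, and the 4'-ester can migrate to O3' once that is free. The benzylic C2–O1 bond ionises under acid, opens through the ring B quinone methide when O4' is a free phenoxide, and can be hydrogenolysed. Ring A captures electrophiles such as formaldehyde equivalents.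
- The esters are therefore introduced in the last step but one, and the final deprotection must be neutral.

## Retrosynthesis

**17 ⇒ 16.** Eight benzyl C–O bonds are cut (six on the galloyl rings, O5 and O3'). Hydrogenolysis is the one global deprotection that is neutral, spares aryl esters and leaves only toluene. 16 is asked to carry benzyl groups on every oxygen that ends as a free phenol.

**16 ⇒ 14 + 15.** The two ester bonds O7–C(=O) and O4'–C(=O) are cut in one operation, because both acyl groups are the same. This asks that 14 has exactly these two phenols free. The secondary O3–H is left unprotected, since a phenol outruns a hindered secondary alcohol towards an aroyl chloride when no acyl-transfer catalyst is present. 15 is the commercial tribenzyl galloyl chloride.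

**14 ⇒ 13.** Two methoxymethyl (MOM) acetals on O7 and O4' are cut. MOM is orthogonal to benzyl, survives base, hydrogenation and borane, and can be removed without base, which the 4'-hydroxybenzyl ether at C2 would not tolerate for long.

**13 ⇒ 11 (key disconnection).** The C3–O bond and the C2–H bond are cut together, which leads to the achiral, planar 4H-chromene 11. This is preferred over cutting O1–C2 because one reagent-controlled syn addition then makes both stereocentres at once, and the trans relationship follows from the mechanism. 11 has no stereocentre, so nothing has to be carried or protected before this step. The forward reaction must put boron on C3 and choose one face of C2=C3.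

**11 ⇒ 9 ⇒ 8.** The enol ether bond O1–C2 is cut to give the phenol ketone 9, which closes through hemiketal 10 and loses water towards C3, the only carbon with β-hydrogens. 9 is traced to enone 8 by adding the C3=C4 double bond, so that an aldol condensation can make the chain.

**8 ⇒ 3 + 6.** The C3–C4 bond is cut. Aldehyde 3 supplies ring A and C4; ketone 6 supplies ring B, C2 and C3; aldol 7 is the intermediate. The two carbonyl groups that differentiate the phenols also make the carbon chain, and then disappear into the C4 methylene group and the C2 enol ether carbon.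

**3 ⇒ 2 ⇒ 1 and 6 ⇒ 5 ⇒ 4.** In each commercial hydroxy carbonyl compound the hydroxyl para to the carbonyl group is alkylated first with MOMCl, and a benzyl group follows. In 2 the benzylation stops after one ortho oxygen because the last hydroxyl is chelated; that oxygen becomes O1.

## Roads not taken

**Alternative 1 (the most obvious):** cut O1–C2 and the two C–O bonds at C2 and C3.
- Forward: (E)-1,3-diarylpropene A1, Sharpless asymmetric dihydroxylation to diol A2, then cyclic orthoformate formation and attack of the phenol oxygen on C2 with inversion, arriving at 13.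
- A1 must be made by C-alkylation of a phenol whose two other oxygens carry different groups. Such a phenol has two different free ortho carbons and nothing to tell them apart, so the O5/O7 differentiation is lost at the first C–C bond. In 3 the C4 carbon is already in place as the formyl group.
- Three operations (dihydroxylation, orthoester cyclisation, formate cleavage) do what step 8 does in one.
- The ring closure passes through a species with cationic character at C2, stabilised by ring B, so the trans/cis outcome depends on the substrate. Its acidic conditions also endanger the MOM groups.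

**Alternative 2:** cut C4–C4a and O1–C8a on ring A, together with O1–C2.
- Forward: the 3,5-dioxygenated benzyne from silyl triflate A3 (CsF) takes up the carbonyl group of enal A4 in a formal (2+2) addition. Ring opening gives an o-quinone methide and oxa-6π closure gives 2H-chromene A5.
- The regiochemistry would be right: the C5 oxygen beside the triple bond sends the carbonyl oxygen to C8a and the carbon to C4a.
- A3 needs three different oxygen substituents and a silyl group on one particular CH of a phloroglucinol. There is no symmetry or chelation to place them, and ortho-metalation would be steered by MOM to the wrong carbon. The run-up is much longer than the two steps to 3.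
- A5 is formed as a racemate, because C2 arises in an uncontrolled electrocyclisation. Hydroboration of A5 would relay C2 to C3 but not fix the absolute configuration, so a resolution or an isomerisation to 11 would still be needed.

**Alternative 3:** cut C2–C1'.
- Forward: enantioselective conjugate addition of arylboronic acid A7 to chromone A6 (Pd(OCOCF3)2 with a chiral pyridine-oxazoline ligand) to give (S)-flavanone A8.
- This sets C2 only. The oxygen sits on C4 and must be moved to C3 by reduction, dehydration and hydroboration, so the second stereocentre is set separately and three steps are added.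
- In A8 the C2 stereocentre is β to a ketone and carries an aryloxy leaving group, so base opens the ring to the chalcone and racemises it. The chosen route has no stereocentre before step 8.

Key step: step 8

Remark: the face of 11 attacked in step 8 is assigned by analogy with 1-arylcycloalkenes; if the other face is preferred, IpcBH2 from (−)-α-pinene is used and nothing else changes.
Remark: 15 is taken as a commercial acid chloride; MOMCl, BnBr and IpcBH2 (monoisopinocampheylborane, from (+)-α-pinene) are treated as reagents.

## Route

Step 1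
Reactants: 1 2,4,6-trihydroxybenzaldehyde
Product: 2 2,6-dihydroxy-4-(methoxymethoxy)benzaldehyde
Conditions: MOMCl (1.0 equiv), i-Pr2NEt (1.0 equiv), THF, −10 °C
Reagents that add atoms: chloromethyl methyl ether, COCCl
Why: Phenol O-alkylation (Williamson type); with one equivalent of base only the most acidic hydroxyl, O4–H para to the formyl group, is deprotonated, while both ortho hydroxyls are held by the formyl oxygen. This oxygen becomes O7.

Step 2
Reactants: 2 2,6-dihydroxy-4-(methoxymethoxy)benzaldehyde
Product: 3 2-(benzyloxy)-6-hydroxy-4-(methoxymethoxy)benzaldehyde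
Conditions: BnBr (1.05 equiv), K2CO3, DMF, rt
Reagents that add atoms: benzyl bromide, BrCc1ccccc1
Why: Williamson ether synthesis on one of two equivalent ortho hydroxyls; the remaining one is then locked in a hydrogen bond to the formyl group and resists a second alkylation under these mild conditions. The benzylated oxygen becomes O5 and the free one O1.

Step 3
Reactants: 4 1-(3,4-dihydroxyphenyl)ethanone
Product: 5 1-[3-hydroxy-4-(methoxymethoxy)phenyl]ethanone
Conditions: MOMCl (1.05 equiv), i-Pr2NEt (1.05 equiv), CH2Cl2, 0 °C
Reagents that add atoms: chloromethyl methyl ether, COCCl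
Why: Same principle as step 1: O4–H, para to the acetyl group, is the more acidic hydroxyl of the catechol and is alkylated first. This oxygen becomes O4'.

Step 4
Reactants: 5 1-[3-hydroxy-4-(methoxymethoxy)phenyl]ethanone
Product: 6 1-[3-(benzyloxy)-4-(methoxymethoxy)phenyl]ethanone
Conditions: BnBr (1.2 equiv), K2CO3, DMF, 50 °C
Reagents that add atoms: benzyl bromide, BrCc1ccccc1
Why: Williamson ether synthesis of the remaining meta hydroxyl, the future O3'.

Step 5
Reactants: 3 2-(benzyloxy)-6-hydroxy-4-(methoxymethoxy)benzaldehyde; 6 1-[3-(benzyloxy)-4-(methoxymethoxy)phenyl]ethanone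
Product: 8 (E)-3-[2-(benzyloxy)-6-hydroxy-4-(methoxymethoxy)phenyl]-1-[3-(benzyloxy)-4-(methoxymethoxy)phenyl]prop-2-en-1-one, via β-hydroxy ketone 7 (not isolated)
Conditions: KOH (50% aq), EtOH, rt
Reagents that add atoms: none
Why: Claisen–Schmidt condensation: the enolate of 6 adds to the formyl group of 3 (C3–C4 bond) and aldol 7 loses water by E1cB to the conjugated E enone. The phenoxide of 3 slows the addition but is tolerated, and the ethers are stable to hydroxide.

Step 6
Reactants: 8 (E)-3-[2-(benzyloxy)-6-hydroxy-4-(methoxymethoxy)phenyl]-1-[3-(benzyloxy)-4-(methoxymethoxy)phenyl]prop-2-en-1-one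
Product: 9 3-[2-(benzyloxy)-6-hydroxy-4-(methoxymethoxy)phenyl]-1-[3-(benzyloxy)-4-(methoxymethoxy)phenyl]propan-1-one
Conditions: H2 (1 atm), 10% Pd/C, Ph2S (cat.), EtOAc, rt
Reagents that add atoms: none
Why: Chemoselective heterogeneous hydrogenation of the enone C=C; diphenyl sulfide tempers the palladium surface so that the benzyl ethers and the aryl ketone are left alone. 9 may sit in equilibrium with its cyclic hemiketal, which does not matter for step 7.

Step 7
Reactants: 9 3-[2-(benzyloxy)-6-hydroxy-4-(methoxymethoxy)phenyl]-1-[3-(benzyloxy)-4-(methoxymethoxy)phenyl]propan-1-one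
Product: 11 5-(benzyloxy)-2-[3-(benzyloxy)-4-(methoxymethoxy)phenyl]-7-(methoxymethoxy)-4H-chromene, via cyclic hemiketal 10 (not isolated)
Conditions: PPTS (cat.), 4 Å MS, toluene, 80 °C; used without storage
Reagents that add atoms: none
Why: Acid-catalysed cyclodehydration of a phenolic δ-hydroxy ketone: O1–H adds to the C2 carbonyl (6-exo-trig) to give hemiketal 10, which loses water towards C3, the only carbon with β-hydrogens. The weak acid and removal of water spare the MOM acetals and limit self-condensation of the enol ether.

Step 8
Reactants: 11 5-(benzyloxy)-2-[3-(benzyloxy)-4-(methoxymethoxy)phenyl]-7-(methoxymethoxy)-4H-chromene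
Product: 13 (2R,3S)-5-(benzyloxy)-2-[3-(benzyloxy)-4-(methoxymethoxy)phenyl]-7-(methoxymethoxy)chroman-3-ol, via organoborane 12 (not isolated)
Conditions: IpcBH2 (from (+)-α-pinene, 1.3 equiv), THF, −25 °C; then NaOH (3 M), 30% H2O2, 0 °C
Reagents that add atoms: hydrogen peroxide, OO
Why: Brown asymmetric hydroboration–oxidation: the B–H bond of IpcBH2 adds across C2=C3 through a four-centre transition state, boron to C3 and hydrogen to C2, because O1 and ring B both stabilise positive charge at C2. The closest known reaction type is the IpcBH2 hydroboration of 1-arylcycloalkenes, and achiral boranes are known to turn 2-aryl-4H-chromenes into 2,3-trans-flavan-3-ols. No ring is closed in this step. C2 and C3 are created together: H and B enter on one face, so ring B on C2 and boron on C3 end on opposite faces, and oxidation of the C–B bond with retention gives the trans alcohol without any reliance on substrate bias. The absolute configuration at both centres is set by the isopinocampheyl group, which selects one face of the planar, achiral alkene; the reagent from (+)-α-pinene is chosen because it gives the (S)-carbinol from 1-arylcycloalkenes, which corresponds to 3S here. The step needs regioselectivity, secured by the enol ether and styrene polarisations acting in the same direction, and face selectivity, secured by the trisubstituted aryl alkene pattern that suits IpcBH2. Low temperature and immediate oxidation suppress β-elimination across the C2–O1 bond of 12, which lies anti to the C3–B bond. MOM and benzyl ethers are inert to the borane and to alkaline peroxide.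

Step 9
Reactants: 13 (2R,3S)-5-(benzyloxy)-2-[3-(benzyloxy)-4-(methoxymethoxy)phenyl]-7-(methoxymethoxy)chroman-3-ol
Product: 14 (2R,3S)-5-(benzyloxy)-2-[3-(benzyloxy)-4-hydroxyphenyl]chroman-3,7-diol
Conditions: ZnBr2 (2 equiv), n-PrSH (4 equiv), CH2Cl2, 0 °C
Reagents that add atoms: none
Why: Lewis-acid-assisted thiolysis of the two phenolic MOM acetals; the thiol captures the methoxymethyl cation so that it cannot alkylate the electron-rich ring A. Benzyl ethers, the C2–O1 ether and both stereocentres should be untouched at 0 °C.

Step 10
Reactants: 14 (2R,3S)-5-(benzyloxy)-2-[3-(benzyloxy)-4-hydroxyphenyl]chroman-3,7-diol; 15 3,4,5-tris(benzyloxy)benzoyl chloride (2.1 equiv)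
Product: 16 (2R,3S)-5-(benzyloxy)-2-[3-(benzyloxy)-4-{[3,4,5-tris(benzyloxy)benzoyl]oxy}phenyl]-3-hydroxychroman-7-yl 3,4,5-tris(benzyloxy)benzoate
Conditions: Et3N (2.5 equiv), CH2Cl2, 0 °C
Reagents that add atoms: none
Why: Chemoselective O-acylation of phenols by an aroyl chloride: with Et3N and no acyl-transfer catalyst the two phenols react far faster than the hindered secondary O3–H. O5 and O3' are benzylated, so only O7 and O4' can be acylated and no acyl migration is possible at this stage; the short time at 0 °C should keep the 4'-phenoxide from opening ring C.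

Step 11
Reactants: 16 (2R,3S)-5-(benzyloxy)-2-[3-(benzyloxy)-4-{[3,4,5-tris(benzyloxy)benzoyl]oxy}phenyl]-3-hydroxychroman-7-yl 3,4,5-tris(benzyloxy)benzoate
Product: 17 catechin 7,4'-di-O-gallate
Conditions: H2 (1 atm), Pd(OH)2/C, THF/EtOAc, rt; filtration and evaporation without base
Reagents that add atoms: none
Why: Hydrogenolysis of eight benzyl ethers under neutral conditions; aryl esters are stable, and the neutral, non-nucleophilic medium disfavours migration of the 4'-galloyl group to the freed O3'–H. The stereocentres are not involved.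

## Compound list

1 | 2,4,6-trihydroxybenzaldehyde | O=Cc1c(O)cc(O)cc1O | starting material
2 | 2,6-dihydroxy-4-(methoxymethoxy)benzaldehyde | COCOc1cc(O)c(C=O)c(O)c1 | intermediate
3 | 2-(benzyloxy)-6-hydroxy-4-(methoxymethoxy)benzaldehyde | COCOc1cc(O)c(C=O)c(OCc2ccccc2)c1 | intermediate
4 | 1-(3,4-dihydroxyphenyl)ethanone | CC(=O)c1ccc(O)c(O)c1 | starting material
5 | 1-[3-hydroxy-4-(methoxymethoxy)phenyl]ethanone | CC(=O)c1ccc(OCOC)c(O)c1 | intermediate
6 | 1-[3-(benzyloxy)-4-(methoxymethoxy)phenyl]ethanone | CC(=O)c1ccc(OCOC)c(OCc2ccccc2)c1 | intermediate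
7 | 3-[2-(benzyloxy)-6-hydroxy-4-(methoxymethoxy)phenyl]-1-[3-(benzyloxy)-4-(methoxymethoxy)phenyl]-3-hydroxypropan-1-one (racemic aldol) | COCOc1cc(O)c(C(O)CC(=O)c2ccc(OCOC)c(OCc3ccccc3)c2)c(OCc2ccccc2)c1 | intermediate
8 | (E)-3-[2-(benzyloxy)-6-hydroxy-4-(methoxymethoxy)phenyl]-1-[3-(benzyloxy)-4-(methoxymethoxy)phenyl]prop-2-en-1-one | COCOc1cc(O)c(/C=C/C(=O)c2ccc(OCOC)c(OCc3ccccc3)c2)c(OCc2ccccc2)c1 | intermediate
9 | 3-[2-(benzyloxy)-6-hydroxy-4-(methoxymethoxy)phenyl]-1-[3-(benzyloxy)-4-(methoxymethoxy)phenyl]propan-1-one | COCOc1cc(O)c(CCC(=O)c2ccc(OCOC)c(OCc3ccccc3)c2)c(OCc2ccccc2)c1 | intermediate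
10 | 5-(benzyloxy)-2-[3-(benzyloxy)-4-(methoxymethoxy)phenyl]-7-(methoxymethoxy)chroman-2-ol (racemic hemiketal) | COCOc1cc(OCc2ccccc2)c2c(c1)OC(O)(c1ccc(OCOC)c(OCc3ccccc3)c1)CC2 | intermediate
11 | 5-(benzyloxy)-2-[3-(benzyloxy)-4-(methoxymethoxy)phenyl]-7-(methoxymethoxy)-4H-chromene | COCOc1cc(OCc2ccccc2)c2c(c1)OC(c1ccc(OCOC)c(OCc3ccccc3)c1)=CC2 | intermediate
12 | [(2S,3S)-5-(benzyloxy)-2-[3-(benzyloxy)-4-(methoxymethoxy)phenyl]-7-(methoxymethoxy)chroman-3-yl][(1R,2S,3R,5R)-isopinocampheyl]borane (2,3-trans, same spatial arrangement as 13) | C[C@@H]1[C@H]2C[C@H](C2(C)C)C[C@H]1B[C@H]1Cc2c(OCc3ccccc3)cc(OCOC)cc2O[C@@H]1c1ccc(OCOC)c(OCc2ccccc2)c1 | intermediate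
13 | (2R,3S)-5-(benzyloxy)-2-[3-(benzyloxy)-4-(methoxymethoxy)phenyl]-7-(methoxymethoxy)chroman-3-ol | COCOc1cc(OCc2ccccc2)c2c(c1)O[C@H](c1ccc(OCOC)c(OCc3ccccc3)c1)[C@@H](O)C2 | intermediate
14 | (2R,3S)-5-(benzyloxy)-2-[3-(benzyloxy)-4-hydroxyphenyl]chroman-3,7-diol | Oc1cc(OCc2ccccc2)c2c(c1)O[C@H](c1ccc(O)c(OCc3ccccc3)c1)[C@@H](O)C2 | intermediate
15 | 3,4,5-tris(benzyloxy)benzoyl chloride | O=C(Cl)c1cc(OCc2ccccc2)c(OCc2ccccc2)c(OCc2ccccc2)c1 | starting material
16 | (2R,3S)-5-(benzyloxy)-2-[3-(benzyloxy)-4-{[3,4,5-tris(benzyloxy)benzoyl]oxy}phenyl]-3-hydroxychroman-7-yl 3,4,5-tris(benzyloxy)benzoate | O=C(Oc1cc(OCc2ccccc2)c2c(c1)O[C@H](c1ccc(OC(=O)c3cc(OCc4ccccc4)c(OCc4ccccc4)c(OCc4ccccc4)c3)c(OCc3ccccc3)c1)[C@@H](O)C2)c1cc(OCc2ccccc2)c(OCc2ccccc2)c(OCc2ccccc2)c1 | intermediate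
17 | catechin 7,4'-di-O-gallate, (2R,3S)-3,5-dihydroxy-2-{3-hydroxy-4-[(3,4,5-trihydroxybenzoyl)oxy]phenyl}chroman-7-yl 3,4,5-trihydroxybenzoate | O=C(Oc1cc(O)c2c(c1)O[C@H](c1ccc(OC(=O)c3cc(O)c(O)c(O)c3)c(O)c1)[C@@H](O)C2)c1cc(O)c(O)c(O)c1 | target

## Step count and uncertain steps

Total: 11 steps. Longest linear sequence: 9 steps (steps 1, 2 and 5–11 from 1; equally steps 3, 4 and 5–11 from 4).

**Step 8 (key step).** Face selection may be insufficient, because the alkene carries the peri 5-benzyloxy group and an oxygen in the ring, which the carbocyclic models lack. The organoborane may also open ring C by β-elimination across C2–O1 before it is oxidised. Any minor enantiomer should be removable by crystallisation of 13. Fallback, from 11 back to 13: hydroboration with BH3·THF and alkaline peroxide should give the racemic trans alcohol F1. A lipase resolution follows (Burkholderia cepacia lipase, vinyl acetate, t-BuOMe). By the empirical rule for secondary alcohols it should acetylate the (2S,3R) enantiomer to the (2S,3R)-acetate F2 and leave 13, which re-enters the route at step 9.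

**Step 7.** The acid may protonate the product enol ether at C3, which leads to dimers, or cleave a MOM acetal. 11 is also prone to air oxidation towards the flavylium level. Fallback, from 9 back to 11: ketalisation (HC(OMe)3, MeOH, PPTS, rt) should give the stable cyclic mixed ketal 2-methoxyflavan F3. Methanol is then removed under basic, aprotic conditions (TMSOTf, i-Pr2NEt, CH2Cl2, −20 °C), so the enol ether never meets a protic acid.

**Step 10.** Acylation may spill over to O3–H or stop at the mono-ester, and the 4'-phenoxide may start to open ring C before it is acylated. Fallback, from 13 to 17: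
- O3–H is benzylated (NaH, BnBr, THF) to the 3-O-benzyl ether F4.
- Thiolysis as in step 9 gives the 3-O-benzyl diphenol F5.
- Acylation with 15 can now be forced (Et3N, DMAP) to the 3-O-benzyl bis-gallate F6.
- Hydrogenolysis as in step 11 removes nine benzyl groups and gives 17.

**Step 11.** The benzylic C2–O1 bond may be hydrogenolysed on the catalyst, and the 4'-galloyl group may migrate to O3' during a long reaction or work-up. Fallback, from 16 to 17: reduction is replaced by Lewis-acid debenzylation with a cation scavenger (BCl3, pentamethylbenzene, CH2Cl2, −78 °C), which involves neither catalyst nor base; no new compound is made (entry F0).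

**Step 1.** Alkylation may go on to the bis-ether, because 2 is still an acidic phenol. Fallback, from 1 to 3:
- Over-alkylation is made the aim (MOMCl 2.2 equiv, i-Pr2NEt), which stops at the chelated hydroxyl and gives 2-hydroxy-4,6-bis(methoxymethoxy)benzaldehyde F7.
- Forced benzylation (BnBr, K2CO3, DMF, 60 °C) gives 2-(benzyloxy)-4,6-bis(methoxymethoxy)benzaldehyde F8.
- Brief treatment with HCl (cat.) in MeOH at rt should cleave only the acetal ortho to the formyl group, assisted by the hydrogen bond to the formyl oxygen, and give 3.

## Further compounds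

F1 | step 8 | racemic trans-5-(benzyloxy)-2-[3-(benzyloxy)-4-(methoxymethoxy)phenyl]-7-(methoxymethoxy)chroman-3-ol (both enantiomers shown) | COCOc1cc(OCc2ccccc2)c2c(c1)O[C@H](c1ccc(OCOC)c(OCc3ccccc3)c1)[C@@H](O)C2.COCOc1cc(OCc2ccccc2)c2c(c1)O[C@@H](c1ccc(OCOC)c(OCc3ccccc3)c1)[C@H](O)C2
F2 | step 8 | (2S,3R)-5-(benzyloxy)-2-[3-(benzyloxy)-4-(methoxymethoxy)phenyl]-7-(methoxymethoxy)chroman-3-yl acetate | COCOc1cc(OCc2ccccc2)c2c(c1)O[C@@H](c1ccc(OCOC)c(OCc3ccccc3)c1)[C@H](OC(C)=O)C2
F3 | step 7 | 5-(benzyloxy)-2-[3-(benzyloxy)-4-(methoxymethoxy)phenyl]-2-methoxy-7-(methoxymethoxy)chromane (racemic) | COCOc1cc(OCc2ccccc2)c2c(c1)OC(OC)(c1ccc(OCOC)c(OCc3ccccc3)c1)CC2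
F4 | step 10 | (2R,3S)-3,5-bis(benzyloxy)-2-[3-(benzyloxy)-4-(methoxymethoxy)phenyl]-7-(methoxymethoxy)chromane | COCOc1cc(OCc2ccccc2)c2c(c1)O[C@H](c1ccc(OCOC)c(OCc3ccccc3)c1)[C@@H](OCc1ccccc1)C2
F5 | step 10 | (2R,3S)-3,5-bis(benzyloxy)-2-[3-(benzyloxy)-4-hydroxyphenyl]chroman-7-ol | Oc1cc(OCc2ccccc2)c2c(c1)O[C@H](c1ccc(O)c(OCc3ccccc3)c1)[C@@H](OCc1ccccc1)C2
F6 | step 10 | (2R,3S)-3,5-bis(benzyloxy)-2-[3-(benzyloxy)-4-{[3,4,5-tris(benzyloxy)benzoyl]oxy}phenyl]chroman-7-yl 3,4,5-tris(benzyloxy)benzoate | O=C(Oc1cc(OCc2ccccc2)c2c(c1)O[C@H](c1ccc(OC(=O)c3cc(OCc4ccccc4)c(OCc4ccccc4)c(OCc4ccccc4)c3)c(OCc3ccccc3)c1)[C@@H](OCc1ccccc1)C2)c1cc(OCc2ccccc2)c(OCc2ccccc2)c(OCc2ccccc2)c1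
F0 | step 11 | none | none
F7 | step 1 | 2-hydroxy-4,6-bis(methoxymethoxy)benzaldehyde | COCOc1cc(O)c(C=O)c(OCOC)c1
F8 | step 1 | 2-(benzyloxy)-4,6-bis(methoxymethoxy)benzaldehyde | COCOc1cc(OCOC)c(C=O)c(OCc2ccccc2)c1
A1 | alternative 1 | (E)-3-(benzyloxy)-2-{3-[3-(benzyloxy)-4-(methoxymethoxy)phenyl]prop-2-en-1-yl}-5-(methoxymethoxy)phenol | COCOc1cc(O)c(C/C=C/c2ccc(OCOC)c(OCc3ccccc3)c2)c(OCc2ccccc2)c1
A2 | alternative 1 | (1S,2S)-3-[2-(benzyloxy)-6-hydroxy-4-(methoxymethoxy)phenyl]-1-[3-(benzyloxy)-4-(methoxymethoxy)phenyl]propane-1,2-diol | COCOc1cc(O)c(C[C@H](O)[C@@H](O)c2ccc(OCOC)c(OCc3ccccc3)c2)c(OCc2ccccc2)c1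
A3 | alternative 2 | 3-(benzyloxy)-5-(methoxymethoxy)-2-(trimethylsilyl)phenyl trifluoromethanesulfonate | COCOc1cc(OCc2ccccc2)c([Si](C)(C)C)c(OS(=O)(=O)C(F)(F)F)c1
A4 | alternative 2 | (E)-3-[3-(benzyloxy)-4-(methoxymethoxy)phenyl]prop-2-enal | O=C/C=C/c1ccc(OCOC)c(OCc2ccccc2)c1
A5 | alternative 2 | 5-(benzyloxy)-2-[3-(benzyloxy)-4-(methoxymethoxy)phenyl]-7-(methoxymethoxy)-2H-chromene (racemic) | COCOc1cc(OCc2ccccc2)c2c(c1)OC(c1ccc(OCOC)c(OCc3ccccc3)c1)C=C2
A6 | alternative 3 | 5-(benzyloxy)-7-(methoxymethoxy)-4H-chromen-4-one | COCOc1cc(OCc2ccccc2)c2c(c1)OC=CC2=O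
A7 | alternative 3 | [3-(benzyloxy)-4-(methoxymethoxy)phenyl]boronic acid | COCOc1ccc(B(O)O)cc1OCc1ccccc1
A8 | alternative 3 | (2S)-5-(benzyloxy)-2-[3-(benzyloxy)-4-(methoxymethoxy)phenyl]-7-(methoxymethoxy)chroman-4-one | COCOc1cc(OCc2ccccc2)c2c(c1)O[C@H](c1ccc(OCOC)c(OCc3ccccc3)c1)CC2=O
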